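**Strategy**

Everything hangs on the O1–C2 bond of ring B (O1, C2, C3, C4, C4a, C8a). The β-aryloxy ketone O1–C2–C3–C4(=O) with trans methyl groups on C2 and C3 is read as a phenol added across a tigloyl enone. One cinchona-thiourea-catalysed 6-endo oxa-Michael closure makes that bond, closes ring B and fixes C2; C3 follows by equilibration. The precursor is 2-tigloylphloroglucinol whose para hydroxyl is silylated, leaving two equivalent ortho phenols. Afterwards C6 is alkylated reductively with a verbenone-derived cyclobutane aldehyde, C8 is annulated with phenylpropynal under carbene catalysis, and C6 is prenylated with dearomatisation.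

Key step: step 4

**Remarks on the chemistry (assumptions)**

- (1S,5S)-(−)-Verbenone 9, the commercial allylic-oxidation product of (1S,5S)-(−)-α-pinene, is taken as the chiral-pool entry; its two ring stereocentres become those of the cyclobutane.
- 3-Phenylprop-2-ynal 15 replaces cinnamaldehyde as the three-carbon unit, so that the cinnamoyl azolium forms without an external oxidant, which the electron-rich phloroglucinol ring would not tolerate.
- The sense of induction of the chiral catalyst in step 12 is assigned by analogy; the mirror-image catalyst is used if a pilot run shows the opposite sense. In steps 4 and 11 whichever pseudoenantiomer or enantiomer of the catalyst delivers the drawn configuration in a pilot run is taken.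
- Compounds 18 and 19 are written as the C5-enol/C7-keto tautomer of the target SMILES.

**Route**

Step 1
Reactants: 1 tiglic acid
Product: 2 tigloyl chloride
Conditions: (COCl)2, DMF (cat.), CH2Cl2, 0 °C → rt
Reagents that add atoms: oxalyl chloride, ClC(=O)C(=O)Cl
Why: Activation of the acid by oxalyl chloride and catalytic DMF gives the acid chloride under neutral conditions that leave the E-trisubstituted alkene untouched (acid chloride formation).

Step 2
Reactants: 2 tigloyl chloride, 3 phloroglucinol
Product: 4 2-tigloylphloroglucinol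
Conditions: AlCl3 (3.5 equiv), PhNO2/CH2Cl2, 0 → 20 °C; ice/aq. HCl
Reagents that add atoms: none
Why: Friedel–Crafts C-acylation of the threefold-activated arene, run with phloroglucinol in excess against diacylation and kept at or below room temperature so that the aluminium-chelated ortho-hydroxyaryl enone is quenched before acid-promoted ring closure can set in.

Step 3
Reactants: 4 2-tigloylphloroglucinol
Product: 5 (E)-1-{4-[(tert-butyldimethylsilyl)oxy]-2,6-dihydroxyphenyl}-2-methylbut-2-en-1-one
Conditions: TBSCl (1.0 equiv), imidazole, DMF/CH2Cl2, −20 °C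
Reagents that add atoms: tert-butyldimethylsilyl chloride, CC(C)(C)[Si](C)(C)Cl
Why: The para hydroxyl is the most acidic and the only one neither hydrogen-bonded to nor flanked by the acyl group, so one equivalent of silyl chloride at low temperature should silylate it selectively (phenol silylation) and leave the two ortho phenols equivalent.

Step 4
Reactants: 5 (E)-1-{4-[(tert-butyldimethylsilyl)oxy]-2,6-dihydroxyphenyl}-2-methylbut-2-en-1-one
Product: 7 (2R,3R)-7-[(tert-butyldimethylsilyl)oxy]-5-hydroxy-2,3-dimethylchroman-4-one, via cis-chromanone silyl ether 6 (not isolated)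
Conditions: N-[3,5-bis(trifluoromethyl)phenyl]thiourea of 9-amino-9-deoxy-epi-quinine or 9-amino-9-deoxy-epi-quinidine (10 mol%, with the pseudoenantiomer chosen for (2R,3R)-7), PhCl, 0 °C → rt; then 45 °C
Reagents that add atoms: none
Why: The quinuclidine nitrogen deprotonates one ortho phenol while the thiourea hydrogen-bonds the enone carbonyl, the ammonium phenoxide adds to the β-carbon of the tigloyl enone, and protonation of the enol at C3 releases the catalyst. The closest known reaction is the cinchona-alkaloid-catalysed intramolecular oxa-Michael addition of ortho-tigloylphenols to 2,3-dimethylchromanones. Ring B is closed in the 6-endo-trig mode through formation of O1–C2. C2 is set by enantioface selection of the enone inside the chiral ion pair; C3 is first set by kinetic protonation and is then equilibrated through the enol to the trans diequatorial arrangement, with the chiral base still present so that any ring-opened material recloses under catalyst control. The step needs only enantioselectivity, because the two ortho hydroxyls are interchangeable, the silylated para oxygen cannot compete as acid or nucleophile, and the non-polar solvent suppresses the uncatalysed racemic closure.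

Step 5
Reactants: 7 (2R,3R)-7-[(tert-butyldimethylsilyl)oxy]-5-hydroxy-2,3-dimethylchroman-4-one
Product: 8 (2R,3R)-5,7-dihydroxy-2,3-dimethylchroman-4-one
Conditions: KHF2, MeOH, rt
Reagents that add atoms: none
Why: Bifluoride cleaves aryl silyl ethers under weakly acidic conditions (fluoride desilylation) that should neither enolise C3 nor open ring B, so both stereocentres are kept.

Step 6
Reactants: 9 (1S,5S)-(−)-verbenone
Product: 10 (1S,3R)-3-acetyl-2,2-dimethylcyclobutane-1-carboxylic acid
Conditions: RuCl3 hydrate (2 mol%), NaIO4 (4.1 equiv), MeCN/EtOAc/H2O, rt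
Reagents that add atoms: sodium periodate, [Na+].[O-]I(=O)(=O)=O
Why: RuO4 generated catalytically from RuCl3 and periodate cleaves the enone C=C bond and the resulting α-keto acid loses CO2 oxidatively (oxidative alkene cleavage), which leaves the cis-1,3-disubstituted cyclobutane with both ring stereocentres of verbenone untouched.

Step 7
Reactants: 10 (1S,3R)-3-acetyl-2,2-dimethylcyclobutane-1-carboxylic acid
Product: 11 methyl (1S,3R)-3-acetyl-2,2-dimethylcyclobutane-1-carboxylate
Conditions: Me3SiCHN2, MeOH/toluene, 0 °C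
Reagents that add atoms: trimethylsilyldiazomethane, C[Si](C)(C)C=[N+]=[N-]
Why: Diazomethane released from the silyl reagent and methanol O-methylates the acid under neutral conditions (esterification), so neither the centre next to the ketone nor the one next to the carboxyl can epimerise.

Step 8
Reactants: 11 methyl (1S,3R)-3-acetyl-2,2-dimethylcyclobutane-1-carboxylate
Product: 12 methyl (1S,3S)-2,2-dimethyl-3-(prop-1-en-2-yl)cyclobutane-1-carboxylate
Conditions: Zn, CH2Br2, TiCl4, THF/CH2Cl2, 0 °C → rt
Reagents that add atoms: dibromomethane, BrCBr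
Why: The non-basic Takai–Lombardo methylene reagent methylenates ketones but not esters and does not enolise the acetyl group, so the cis relationship on the cyclobutane should be retained (carbonyl methylenation).

Step 9
Reactants: 12 methyl (1S,3S)-2,2-dimethyl-3-(prop-1-en-2-yl)cyclobutane-1-carboxylate
Product: 13 (1S,3S)-2,2-dimethyl-3-(prop-1-en-2-yl)cyclobutane-1-carbaldehyde
Conditions: i-Bu2AlH (1.05 equiv), CH2Cl2, −78 °C; MeOH, aq. potassium sodium tartrate
Reagents that add atoms: none
Why: At −78 °C the hindered ester takes up one hydride and the aluminium hemiacetal survives until work-up, giving the aldehyde without over-reduction (partial ester reduction); the aldehyde is used at once to protect its α-stereocentre.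

Step 10
Reactants: 8 (2R,3R)-5,7-dihydroxy-2,3-dimethylchroman-4-one, 13 (1S,3S)-2,2-dimethyl-3-(prop-1-en-2-yl)cyclobutane-1-carbaldehyde
Product: 14 (2R,3R)-6-{[(1R,3S)-2,2-dimethyl-3-(prop-1-en-2-yl)cyclobutyl]methyl}-5,7-dihydroxy-2,3-dimethylchroman-4-one
Conditions: diethyl 2,6-dimethyl-1,4-dihydropyridine-3,5-dicarboxylate (Hantzsch ester, 1.2 equiv), L-proline (10 mol%), EtOH/CH2Cl2, rt; 13 limiting
Reagents that add atoms: none
Why: Knoevenagel-type condensation of the aldehyde with the enolic C6 gives an ortho-quinone methide that the dihydropyridine reduces in situ (three-component reductive alkylation); C6 should react first because the C4=O···HO–C5 hydrogen bond fixes the C6=C7 enol between the two free hydroxyls, the aldehyde is limiting to avoid a second alkylation at C8, and no new stereocentre is formed while the cyclobutane centres are carried through.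

Step 11
Reactants: 14 (2R,3R)-6-{[(1R,3S)-2,2-dimethyl-3-(prop-1-en-2-yl)cyclobutyl]methyl}-5,7-dihydroxy-2,3-dimethylchroman-4-one, 15 3-phenylprop-2-ynal
Product: 17 methyl (3S)-3-[(2R,3R)-6-{[(1R,3S)-2,2-dimethyl-3-(prop-1-en-2-yl)cyclobutyl]methyl}-5,7-dihydroxy-2,3-dimethyl-4-oxo-3,4-dihydro-2H-chromen-8-yl]-3-phenylpropanoate, via tricyclic aryl lactone 16 (not isolated)
Conditions: cis-2-mesityl-5a,10b-dihydro-4H,6H-indeno[2,1-b][1,2,4]triazolo[4,3-d][1,4]oxazin-2-ium chloride (10 mol%, of the enantiomeric series that gives the (10S)-lactone 16), toluene, 40 °C; then MeOH, K2CO3 (cat.), 0 °C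
Reagents that add atoms: methanol, CO
Why: The carbene converts the ynal by internal redox into a cinnamoyl azolium, the O7 enol adds to its carbonyl and a Coates–Claisen [3,3] shift forms the C8–C bond at the only unsubstituted ring carbon before lactonisation on O7 releases the carbene (carbene-catalysed ynal–enol annulation); the benzylic centre is set by the aminoindanol scaffold of the catalyst, and methanol then opens the activated aryl lactone to free O7 for the dearomatisation.

Step 12
Reactants: 17 methyl (3S)-3-[(2R,3R)-6-{[(1R,3S)-2,2-dimethyl-3-(prop-1-en-2-yl)cyclobutyl]methyl}-5,7-dihydroxy-2,3-dimethyl-4-oxo-3,4-dihydro-2H-chromen-8-yl]-3-phenylpropanoate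
Product: 18 methyl (3S)-3-[(2R,3R,6R)-6-{[(1R,3S)-2,2-dimethyl-3-(prop-1-en-2-yl)cyclobutyl]methyl}-5-hydroxy-2,3-dimethyl-6-(3-methylbut-2-en-1-yl)-4,7-dioxo-3,4,6,7-tetrahydro-2H-chromen-8-yl]-3-phenylpropanoate
Conditions: prenyl acetate (1.2 equiv), tris(dibenzylideneacetone)dipalladium Pd2(dba)3 (2.5 mol%), N,N'-[(1R,2R)-cyclohexane-1,2-diyl]bis[2-(diphenylphosphanyl)benzamide] (7.5 mol%), Et3N, 1,4-dioxane, rt
Reagents that add atoms: prenyl acetate (3-methylbut-2-en-1-yl acetate), CC(C)=CCOC(C)=O
Why: Tsuji–Trost C-allylation of an acylphloroglucinol with dearomatisation, in which zerovalent palladium ionises the acetate and the ammonium phenoxide attacks the unsubstituted terminus of the π-prenyl cation through C6, the carbon between the two free hydroxyls, while C8 is blocked by its branched substituent and any O-prenyl ether re-ionises; the chiral pocket of the bis(phosphinobenzamide) ligand selects the face of the flat ring and so sets the C6 quaternary centre under reagent control, the resident stereocentres being remote.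

Step 13
Reactants: 18 methyl (3S)-3-[(2R,3R,6R)-6-{[(1R,3S)-2,2-dimethyl-3-(prop-1-en-2-yl)cyclobutyl]methyl}-5-hydroxy-2,3-dimethyl-6-(3-methylbut-2-en-1-yl)-4,7-dioxo-3,4,6,7-tetrahydro-2H-chromen-8-yl]-3-phenylpropanoate
Product: 19 (3S)-3-[(2R,3R,6R)-6-{[(1R,3S)-2,2-dimethyl-3-(prop-1-en-2-yl)cyclobutyl]methyl}-5-hydroxy-2,3-dimethyl-6-(3-methylbut-2-en-1-yl)-4,7-dioxo-3,4,6,7-tetrahydro-2H-chromen-8-yl]-3-phenylpropanoic acid (CNP0103716.3)
Conditions: LiOH, THF/H2O, 0 °C → rt; aq. HCl to pH 3
Reagents that add atoms: lithium hydroxide, [Li+].[OH-]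
Why: Hydroxide saponifies the unhindered methyl ester (ester hydrolysis) while the core is present as its delocalised enolate, which should shut down enolisation at C3 and opening of ring B, so all six stereocentres are retained and acidification gives the target.

**Compound list**

1 | tiglic acid, (E)-2-methylbut-2-enoic acid | C/C=C(\C)C(=O)O | starting material
2 | tigloyl chloride, (E)-2-methylbut-2-enoyl chloride | C/C=C(\C)C(=O)Cl | intermediate
3 | phloroglucinol, benzene-1,3,5-triol | Oc1cc(O)cc(O)c1 | starting material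
4 | 2-tigloylphloroglucinol, (E)-2-methyl-1-(2,4,6-trihydroxyphenyl)but-2-en-1-one | C/C=C(\C)C(=O)c1c(O)cc(O)cc1O | intermediate
5 | (E)-1-{4-[(tert-butyldimethylsilyl)oxy]-2,6-dihydroxyphenyl}-2-methylbut-2-en-1-one | C/C=C(\C)C(=O)c1c(O)cc(O[Si](C)(C)C(C)(C)C)cc1O | intermediate
6 | (2R,3S)-7-[(tert-butyldimethylsilyl)oxy]-5-hydroxy-2,3-dimethylchroman-4-one (cis, not isolated) | O=C1c2c(O)cc(O[Si](C)(C)C(C)(C)C)cc2O[C@H](C)[C@@H]1C | intermediate
7 | (2R,3R)-7-[(tert-butyldimethylsilyl)oxy]-5-hydroxy-2,3-dimethylchroman-4-one (trans) | O=C1c2c(O)cc(O[Si](C)(C)C(C)(C)C)cc2O[C@H](C)[C@H]1C | intermediate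
8 | (2R,3R)-5,7-dihydroxy-2,3-dimethylchroman-4-one | O=C1c2c(O)cc(O)cc2O[C@H](C)[C@H]1C | intermediate
9 | (1S,5S)-(−)-verbenone, (1S,5S)-4,6,6-trimethylbicyclo[3.1.1]hept-3-en-2-one | CC1=CC(=O)[C@H]2C[C@@H]1C2(C)C | starting material
10 | (1S,3R)-3-acetyl-2,2-dimethylcyclobutane-1-carboxylic acid (cis-pinononic acid) | CC(=O)[C@@H]1C[C@H](C(=O)O)C1(C)C | intermediate
11 | methyl (1S,3R)-3-acetyl-2,2-dimethylcyclobutane-1-carboxylate | CC(=O)[C@@H]1C[C@H](C(=O)OC)C1(C)C | intermediate
12 | methyl (1S,3S)-2,2-dimethyl-3-(prop-1-en-2-yl)cyclobutane-1-carboxylate | C=C(C)[C@@H]1C[C@H](C(=O)OC)C1(C)C | intermediate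
13 | (1S,3S)-2,2-dimethyl-3-(prop-1-en-2-yl)cyclobutane-1-carbaldehyde | C=C(C)[C@@H]1C[C@H](C=O)C1(C)C | intermediate
14 | (2R,3R)-6-{[(1R,3S)-2,2-dimethyl-3-(prop-1-en-2-yl)cyclobutyl]methyl}-5,7-dihydroxy-2,3-dimethylchroman-4-one | O=C1c2c(O)c(C[C@H]3C[C@@H](C(C)=C)C3(C)C)c(O)cc2O[C@H](C)[C@H]1C | intermediate
15 | 3-phenylprop-2-ynal | O=CC#Cc1ccccc1 | starting material
16 | (2R,3R,10S)-6-{[(1R,3S)-2,2-dimethyl-3-(prop-1-en-2-yl)cyclobutyl]methyl}-5-hydroxy-2,3-dimethyl-10-phenyl-2,3,9,10-tetrahydro-4H,8H-pyrano[2,3-f]chromene-4,8-dione (lactone between O7 and the C8 side chain, not isolated) | O=C1c2c(O)c(C[C@H]3C[C@@H](C(C)=C)C3(C)C)c4OC(=O)C[C@@H](c5ccccc5)c4c2O[C@H](C)[C@H]1C | intermediate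
17 | methyl (3S)-3-[(2R,3R)-6-{[(1R,3S)-2,2-dimethyl-3-(prop-1-en-2-yl)cyclobutyl]methyl}-5,7-dihydroxy-2,3-dimethyl-4-oxo-3,4-dihydro-2H-chromen-8-yl]-3-phenylpropanoate | O=C1c2c(O)c(C[C@H]3C[C@@H](C(C)=C)C3(C)C)c(O)c([C@@H](CC(=O)OC)c4ccccc4)c2O[C@H](C)[C@H]1C | intermediate
18 | methyl (3S)-3-[(2R,3R,6R)-6-{[(1R,3S)-2,2-dimethyl-3-(prop-1-en-2-yl)cyclobutyl]methyl}-5-hydroxy-2,3-dimethyl-6-(3-methylbut-2-en-1-yl)-4,7-dioxo-3,4,6,7-tetrahydro-2H-chromen-8-yl]-3-phenylpropanoate | C=C(C)[C@@H]1C[C@H](C[C@@]2(CC=C(C)C)C(=O)C([C@@H](CC(=O)OC)c3ccccc3)=C3O[C@H](C)[C@@H](C)C(=O)C3=C2O)C1(C)C | intermediate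
19 | (3S)-3-[(2R,3R,6R)-6-{[(1R,3S)-2,2-dimethyl-3-(prop-1-en-2-yl)cyclobutyl]methyl}-5-hydroxy-2,3-dimethyl-6-(3-methylbut-2-en-1-yl)-4,7-dioxo-3,4,6,7-tetrahydro-2H-chromen-8-yl]-3-phenylpropanoic acid (CNP0103716.3) | C=C(C)[C@@H]1C[C@H](C[C@@]2(CC=C(C)C)C(=O)C([C@@H](CC(=O)O)c3ccccc3)=C3O[C@H](C)[C@@H](C)C(=O)C3=C2O)C1(C)C | target

**Step count**

Total step count: 13. Longest linear sequence: 9 steps (steps 1–5 and 10–13); the verbenone branch (steps 6–9) joins at step 10.

**Steps most likely to fail**

Step 12. The face of the planar ring may be poorly discriminated when C6 attacks the π-prenyl palladium complex, because the resident stereocentres are remote and the ligand may be mismatched; O-prenylation may also persist. Fallback: catalyst control is given up. From 17, classical alkylation with prenyl bromide and NaOMe in MeOH at 0 °C should give 18 together with its C6 epimer, methyl (3S)-3-[(2R,3R,6S)-6-{[(1R,3S)-2,2-dimethyl-3-(prop-1-en-2-yl)cyclobutyl]methyl}-5-hydroxy-2,3-dimethyl-6-(3-methylbut-2-en-1-yl)-4,7-dioxo-3,4,6,7-tetrahydro-2H-chromen-8-yl]-3-phenylpropanoate F1. The two diastereomers are separated by preparative HPLC and the route is rejoined at 18.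

Step 10. The aldehyde may be attacked through C8 instead of C6, a second alkylation may follow, and the α-centre of the aldehyde may epimerise through a proline enamine. Fallback: C6 is blocked before C8 is functionalised.
- From 7, the free 5-hydroxyl directs iodination (benzyltrimethylammonium dichloroiodate, CaCO3, CH2Cl2/MeOH) to the adjacent C6, giving (2R,3R)-7-[(tert-butyldimethylsilyl)oxy]-5-hydroxy-6-iodo-2,3-dimethylchroman-4-one F2.
- KHF2 in MeOH then frees the 7-hydroxyl to give (2R,3R)-5,7-dihydroxy-6-iodo-2,3-dimethylchroman-4-one F3.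
- With C6 occupied, the carbene-catalysed annulation with 15 (catalyst enantiomer chosen for the required benzylic configuration) can only engage C8 and gives (2R,3R,10S)-5-hydroxy-6-iodo-2,3-dimethyl-10-phenyl-2,3,9,10-tetrahydro-4H,8H-pyrano[2,3-f]chromene-4,8-dione F4, which is opened in the same flask with methanol to methyl (3S)-3-[(2R,3R)-5,7-dihydroxy-6-iodo-2,3-dimethyl-4-oxo-3,4-dihydro-2H-chromen-8-yl]-3-phenylpropanoate F5.
- Hydrogenolysis of the aryl iodide (palladium on carbon, H2, Et3N, MeOH, before any alkene is present) gives methyl (3S)-3-[(2R,3R)-5,7-dihydroxy-2,3-dimethyl-4-oxo-3,4-dihydro-2H-chromen-8-yl]-3-phenylpropanoate F6, whose only free ring carbon is C6.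
- Reductive alkylation of F6 with 13 under the conditions of step 10 returns to the route at 17.

Step 4. Enantioface discrimination in the ion pair may be insufficient, the C2 configuration may erode through reversible ring opening during the C3 equilibration, and the cis-to-trans equilibration may stay incomplete. Fallback: asymmetric catalysis is replaced by racemic closure and resolution. From 5, closure and equilibration with Et3N in CHCl3 should give, by way of 6 and its enantiomer (2S,3R)-7-[(tert-butyldimethylsilyl)oxy]-5-hydroxy-2,3-dimethylchroman-4-one F8, the racemic trans-chromanone, that is 7 together with its enantiomer (2S,3S)-7-[(tert-butyldimethylsilyl)oxy]-5-hydroxy-2,3-dimethylchroman-4-one F7. Preparative HPLC on a chiral stationary phase delivers 7, where the route is rejoined.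

**Further compounds**

F1 | step 12 | methyl (3S)-3-[(2R,3R,6S)-6-{[(1R,3S)-2,2-dimethyl-3-(prop-1-en-2-yl)cyclobutyl]methyl}-5-hydroxy-2,3-dimethyl-6-(3-methylbut-2-en-1-yl)-4,7-dioxo-3,4,6,7-tetrahydro-2H-chromen-8-yl]-3-phenylpropanoate | C=C(C)[C@@H]1C[C@H](C[C@]2(CC=C(C)C)C(=O)C([C@@H](CC(=O)OC)c3ccccc3)=C3O[C@H](C)[C@@H](C)C(=O)C3=C2O)C1(C)C
F2 | step 10 | (2R,3R)-7-[(tert-butyldimethylsilyl)oxy]-5-hydroxy-6-iodo-2,3-dimethylchroman-4-one | O=C1c2c(O)c(I)c(O[Si](C)(C)C(C)(C)C)cc2O[C@H](C)[C@H]1C
F3 | step 10 | (2R,3R)-5,7-dihydroxy-6-iodo-2,3-dimethylchroman-4-one | O=C1c2c(O)c(I)c(O)cc2O[C@H](C)[C@H]1C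
F4 | step 10 | (2R,3R,10S)-5-hydroxy-6-iodo-2,3-dimethyl-10-phenyl-2,3,9,10-tetrahydro-4H,8H-pyrano[2,3-f]chromene-4,8-dione | O=C1c2c(O)c(I)c3OC(=O)C[C@@H](c4ccccc4)c3c2O[C@H](C)[C@H]1C
F5 | step 10 | methyl (3S)-3-[(2R,3R)-5,7-dihydroxy-6-iodo-2,3-dimethyl-4-oxo-3,4-dihydro-2H-chromen-8-yl]-3-phenylpropanoate | O=C1c2c(O)c(I)c(O)c([C@@H](CC(=O)OC)c3ccccc3)c2O[C@H](C)[C@H]1C
F6 | step 10 | methyl (3S)-3-[(2R,3R)-5,7-dihydroxy-2,3-dimethyl-4-oxo-3,4-dihydro-2H-chromen-8-yl]-3-phenylpropanoate | O=C1c2c(O)cc(O)c([C@@H](CC(=O)OC)c3ccccc3)c2O[C@H](C)[C@H]1C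
F7 | step 4 | (2S,3S)-7-[(tert-butyldimethylsilyl)oxy]-5-hydroxy-2,3-dimethylchroman-4-one | O=C1c2c(O)cc(O[Si](C)(C)C(C)(C)C)cc2O[C@@H](C)[C@@H]1C
F8 | step 4 | (2S,3R)-7-[(tert-butyldimethylsilyl)oxy]-5-hydroxy-2,3-dimethylchroman-4-one | O=C1c2c(O)cc(O[Si](C)(C)C(C)(C)C)cc2O[C@@H](C)[C@H]1C
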